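**Retrosynthetic overview**

1. Target 26 ← ketone 25 by hydrogenolysis ← styrene 23 by alkene cleavage. The aryl ketone C=O is carried as a C(Ar)=CH–CH3 alkene, so the enolisable benzylic CH(CH2OH) centre stays configurationally inert until the last two steps.
2. The only ring, the butyrolactone, is made in a side branch as the cyclopropane-fused lactone 16 from (R)-epichlorohydrin. Strain-release opening by the ring-B aryl Grignard 17 installs the C4 arylmethyl group; Krapcho dealkoxycarbonylation and trans-selective enolate benzylation then set C3.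
3. Key disconnection: the bond from C5 of the central guaiacyl ring (ring B, the carbon ortho to its phenolic oxygen) to the CH(CH2OH) carbon α to the ketone. This bond and that (S)-stereocentre are formed together by an aromatic Claisen [3,3] rearrangement of aryl allyl ether 10, with 1,3-chirality transfer from a carbinol C–O centre.
4. Ether 10 ← Mitsunobu inversion of 4-bromoguaiacol 9 with the 2-aryl allylic alcohol 8 ← OH-directed trans-hydrostannation/Stille coupling of propargylic alcohol 5 ← asymmetric transfer hydrogenation of ynone 4 (the one catalytic stereocentre that is relayed from oxygen to carbon).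

Key step: step 6

Remark on the chemistry: the target may equilibrate with its cyclic hemiketal (ring-B phenol adding to the ketone); the open keto-phenol drawn in the task is taken as the target. Because the stereocentre α to the ketone is enolisable, every operation after the ketone is unveiled (steps 13 and 14) is kept neutral.

**Route**

Step 1
Reactants: 1 benzyl propargyl ether; 2 N-methoxy-N-methylacetamide
Product: 4 5-(benzyloxy)pent-3-yn-2-one, via lithium acetylide 3 (not isolated)
Conditions: n-BuLi, THF, −78 °C; then 2, −78 → 0 °C; aq. NH4Cl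
Reagents that add atoms: none
Why: Weinreb ketone synthesis; the chelated tetrahedral adduct of the lithium acetylide collapses only on work-up, so acylation should stop at the ynone.

Step 2
Reactants: 4 5-(benzyloxy)pent-3-yn-2-one
Product: 5 (S)-5-(benzyloxy)pent-3-yn-2-ol
Conditions: RuCl[(S,S)-TsDPEN](p-cymene) (1 mol %), i-PrOH, rt
Reagents that add atoms: none
Why: Noyori asymmetric transfer hydrogenation of an alkynyl methyl ketone, in which the (S,S)-catalyst differentiates alkynyl from methyl and should give the (S)-carbinol without touching the alkyne or the benzyl ether.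

Step 3
Reactants: 5 (S)-5-(benzyloxy)pent-3-yn-2-ol
Product: 6 (2S,3Z)-5-(benzyloxy)-3-(tributylstannyl)pent-3-en-2-ol
Conditions: [Cp*RuCl]4 (2 mol %), Bu3SnH, CH2Cl2, rt
Reagents that add atoms: tributyltin hydride, CCCC[SnH](CCCC)CCCC
Why: Hydroxyl-directed ruthenium-catalysed trans-hydrostannation; hydrogen bonding of the free OH to the Ru–Cl unit should place tin on the alkyne carbon next to the carbinol with H anti to it, whereas the OBn side cannot direct.

Step 4
Reactants: 6 (2S,3Z)-5-(benzyloxy)-3-(tributylstannyl)pent-3-en-2-ol; 7 1-(benzyloxy)-4-bromo-2-methoxybenzene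
Product: 8 (2S,3E)-5-(benzyloxy)-3-[4-(benzyloxy)-3-methoxyphenyl]pent-3-en-2-ol
Conditions: Pd(PtBu3)2 (5 mol %), CuI (10 mol %), CsF, DMF, 45 °C
Reagents that add atoms: none
Why: Copper/fluoride-promoted Stille coupling proceeds with retention of alkene geometry, so the aryl group takes the place of tin (aryl cis to CH2OBn, carbinol carbon trans to it) and the carbinol centre is not involved.

Step 5
Reactants: 8 (2S,3E)-5-(benzyloxy)-3-[4-(benzyloxy)-3-methoxyphenyl]pent-3-en-2-ol; 9 4-bromo-2-methoxyphenol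
Product: 10 1-{[(2R,3E)-5-(benzyloxy)-3-[4-(benzyloxy)-3-methoxyphenyl]pent-3-en-2-yl]oxy}-4-bromo-2-methoxybenzene
Conditions: PPh3, DIAD, toluene, 0 °C → rt
Reagents that add atoms: none
Why: Mitsunobu etherification of a phenol with a secondary allylic alcohol is an SN2 displacement of the oxyphosphonium group and should invert the carbinol centre from S to R.

Step 6
Reactants: 10 1-{[(2R,3E)-5-(benzyloxy)-3-[4-(benzyloxy)-3-methoxyphenyl]pent-3-en-2-yl]oxy}-4-bromo-2-methoxybenzene
Product: 12 2-[(2S,3Z)-1-(benzyloxy)-3-[4-(benzyloxy)-3-methoxyphenyl]pent-3-en-2-yl]-4-bromo-6-methoxyphenol, via ortho-dienone 11 (not isolated)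
Conditions: Eu(fod)3 (10 mol %), CHCl3, 60 °C
Reagents that add atoms: none
Why: Aromatic Claisen ([3,3]-sigmatropic) rearrangement: the ArO–CH(CH3) bond breaks while the CH(CH2OBn) terminus of the allyl unit bonds to C6 of the bromoguaiacol, giving dienone 11, which tautomerises to phenol 12; Eu(fod)3, chelated by the ether and OMe oxygens, lowers the temperature needed. The closest known reaction type is the europium-catalysed or thermal Claisen rearrangement of enantioenriched secondary allyl aryl ethers with 1,3-chirality transfer. No ring is closed in the product; the only cyclic array is the six-membered chair-like transition state. The new benzylic stereocentre is controlled by the (R)-C–O centre from steps 2 and 5: the allyl unit reacts suprafacially, so with the E-alkene and the methyl group pseudo-equatorial (outside) the aryl carbon arrives on the face the oxygen leaves, which should give the (2S) centre and a (Z)-C(Ar)=CH–CH3 alkene. The selectivity needed is methyl-outside over methyl-inside; the inside rotamer is penalised by 1,3-diaxial contact with the OMe-bearing carbon of the chelated arene, and it would give the (2R,3E) isomer, which is a geometric isomer and so separable before the alkene is cleaved. Regioselectivity for C6 is secured by the OMe group on the other ortho carbon and the bromine at the para position.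

Step 7
Reactants: 12 2-[(2S,3Z)-1-(benzyloxy)-3-[4-(benzyloxy)-3-methoxyphenyl]pent-3-en-2-yl]-4-bromo-6-methoxyphenol
Product: 13 2-(benzyloxy)-1-[(2S,3Z)-1-(benzyloxy)-3-[4-(benzyloxy)-3-methoxyphenyl]pent-3-en-2-yl]-5-bromo-3-methoxybenzene
Conditions: BnBr, K2CO3, DMF, rt
Reagents that add atoms: benzyl bromide, BrCc1ccccc1
Why: Williamson benzylation caps the only acidic OH so that an aryl Grignard reagent can be formed, and makes all four hydroxyl masks identical for one final hydrogenolysis.

Step 8
Reactants: 14 (R)-epichlorohydrin; 15 diethyl malonate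
Product: 16 ethyl (1S,5R)-2-oxo-3-oxabicyclo[3.1.0]hexane-1-carboxylate
Conditions: NaOEt, EtOH, 0 °C → reflux
Reagents that add atoms: none
Why: Double alkylation of malonate by epichlorohydrin (epoxide opening at CH2, epoxide re-formation by chloride displacement, 3-exo-tet closure with inversion, lactonisation) is the established entry to this cis-fused cyclopropane lactone and transfers the epichlorohydrin chirality to C5, the future lactone C4.

Step 9
Reactants: 13 2-(benzyloxy)-1-[(2S,3Z)-1-(benzyloxy)-3-[4-(benzyloxy)-3-methoxyphenyl]pent-3-en-2-yl]-5-bromo-3-methoxybenzene; 16 ethyl (1S,5R)-2-oxo-3-oxabicyclo[3.1.0]hexane-1-carboxylate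
Product: 18 ethyl (4R)-4-{4-(benzyloxy)-3-[(2S,3Z)-1-(benzyloxy)-3-[4-(benzyloxy)-3-methoxyphenyl]pent-3-en-2-yl]-5-methoxybenzyl}-2-oxooxolane-3-carboxylate (C3 epimers), via arylmagnesium bromide 17 (not isolated)
Conditions: Mg, LiCl, THF, rt; then CuI (20 mol %), 16 (1.3 equiv), THF, −30 → 0 °C; aq. NH4Cl
Reagents that add atoms: none
Why: Copper-catalysed homoconjugate (strain-release) addition of the aryl Grignard reagent opens the doubly activated cyclopropane at its CH2 carbon, leaves the existing stereocentre untouched and gives the product as a stabilised malonate-type enolate that resists further addition.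

Step 10
Reactants: 18 ethyl (4R)-4-{4-(benzyloxy)-3-[(2S,3Z)-1-(benzyloxy)-3-[4-(benzyloxy)-3-methoxyphenyl]pent-3-en-2-yl]-5-methoxybenzyl}-2-oxooxolane-3-carboxylate
Product: 19 (4R)-4-{4-(benzyloxy)-3-[(2S,3Z)-1-(benzyloxy)-3-[4-(benzyloxy)-3-methoxyphenyl]pent-3-en-2-yl]-5-methoxybenzyl}oxolan-2-one
Conditions: LiCl, DMSO, H2O, 140 °C
Reagents that add atoms: none
Why: Krapcho dealkoxycarbonylation removes the activating ester under essentially neutral conditions that leave the lactone, the benzyl ethers, the alkene and both stereocentres intact.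

Step 11
Reactants: 20 4-(benzyloxy)-3-methoxybenzyl alcohol
Product: 21 4-(benzyloxy)-3-methoxybenzyl bromide
Conditions: PBr3, Et2O, 0 °C
Reagents that add atoms: phosphorus tribromide, BrP(Br)Br
Why: Standard conversion of an electron-rich benzylic alcohol to its bromide by bromide displacement of the phosphite ester.

Step 12
Reactants: 19 (4R)-4-{4-(benzyloxy)-3-[(2S,3Z)-1-(benzyloxy)-3-[4-(benzyloxy)-3-methoxyphenyl]pent-3-en-2-yl]-5-methoxybenzyl}oxolan-2-one; 21 4-(benzyloxy)-3-methoxybenzyl bromide
Product: 23 (3R,4R)-3-[4-(benzyloxy)-3-methoxybenzyl]-4-{4-(benzyloxy)-3-[(2S,3Z)-1-(benzyloxy)-3-[4-(benzyloxy)-3-methoxyphenyl]pent-3-en-2-yl]-5-methoxybenzyl}oxolan-2-one, via lithium enolate 22 (not isolated)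
Conditions: LiHMDS, THF, −78 °C; then 21, DMPU, −78 → −40 °C
Reagents that add atoms: none
Why: Alkylation of the lithium enolate of a β-substituted γ-butyrolactone occurs anti to the β-arylmethyl group (substrate control), which should set C3 (R) trans to C4; LiHMDS is too weak to deprotonate the allylic–benzylic C–H.

Step 13
Reactants: 23 (3R,4R)-3-[4-(benzyloxy)-3-methoxybenzyl]-4-{4-(benzyloxy)-3-[(2S,3Z)-1-(benzyloxy)-3-[4-(benzyloxy)-3-methoxyphenyl]pent-3-en-2-yl]-5-methoxybenzyl}oxolan-2-one
Product: 25 (3R,4R)-3-[4-(benzyloxy)-3-methoxybenzyl]-4-{4-(benzyloxy)-3-[(2S)-3-(benzyloxy)-1-[4-(benzyloxy)-3-methoxyphenyl]-1-oxopropan-2-yl]-5-methoxybenzyl}oxolan-2-one, via diol 24 (not isolated)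
Conditions: K2OsO4·2H2O (5 mol %), NMO, acetone/H2O, rt; then NaIO4, THF/pH 7 buffer, 0 °C
Reagents that add atoms: N-methylmorpholine N-oxide, C[N+]1([O-])CCOCC1; water, O
Why: Upjohn dihydroxylation of the only alkene followed by periodate glycol cleavage (Lemieux–Johnson sequence) unveils the aryl ketone and releases acetaldehyde under buffered neutral conditions, so the now enolisable α-aryl centre should not epimerise, and the benzylated phenols cannot be oxidised by periodate.

Step 14
Reactants: 25 (3R,4R)-3-[4-(benzyloxy)-3-methoxybenzyl]-4-{4-(benzyloxy)-3-[(2S)-3-(benzyloxy)-1-[4-(benzyloxy)-3-methoxyphenyl]-1-oxopropan-2-yl]-5-methoxybenzyl}oxolan-2-one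
Product: 26 (3R,4R)-3-(4-hydroxy-3-methoxybenzyl)-4-{4-hydroxy-3-[(2S)-3-hydroxy-1-(4-hydroxy-3-methoxyphenyl)-1-oxopropan-2-yl]-5-methoxybenzyl}oxolan-2-one (CNP0191394.1)
Conditions: H2 (1 atm), Pd(OH)2/C, EtOAc/THF, rt
Reagents that add atoms: none
Why: Catalytic hydrogenolysis cleaves the three aryl benzyl ethers and the primary benzyl ether under neutral conditions that neither epimerise the α-aryl ketone nor open the lactone, and electron-rich 4-alkoxyaryl ketones are reduced much more slowly than O-benzyl groups are cleaved.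

**Compound list**

1 | benzyl propargyl ether | C#CCOCc1ccccc1 | starting material
2 | N-methoxy-N-methylacetamide | CC(=O)N(C)OC | starting material
3 | lithium 3-(benzyloxy)prop-1-yn-1-ide (not isolated) | [Li]C#CCOCc1ccccc1 | intermediate
4 | 5-(benzyloxy)pent-3-yn-2-one | CC(=O)C#CCOCc1ccccc1 | intermediate
5 | (S)-5-(benzyloxy)pent-3-yn-2-ol | C[C@H](O)C#CCOCc1ccccc1 | intermediate
6 | (2S,3Z)-5-(benzyloxy)-3-(tributylstannyl)pent-3-en-2-ol | C[C@H](O)/C([Sn](CCCC)(CCCC)CCCC)=C/COCc1ccccc1 | intermediate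
7 | 1-(benzyloxy)-4-bromo-2-methoxybenzene | COc1cc(Br)ccc1OCc1ccccc1 | starting material
8 | (2S,3E)-5-(benzyloxy)-3-[4-(benzyloxy)-3-methoxyphenyl]pent-3-en-2-ol | C[C@H](O)/C(c1ccc(OCc2ccccc2)c(OC)c1)=C/COCc1ccccc1 | intermediate
9 | 4-bromo-2-methoxyphenol | COc1cc(Br)ccc1O | starting material
10 | 1-{[(2R,3E)-5-(benzyloxy)-3-[4-(benzyloxy)-3-methoxyphenyl]pent-3-en-2-yl]oxy}-4-bromo-2-methoxybenzene | C[C@@H](Oc1ccc(Br)cc1OC)/C(c1ccc(OCc2ccccc2)c(OC)c1)=C/COCc1ccccc1 | intermediate
11 | 6-[(2R,3Z)-1-(benzyloxy)-3-[4-(benzyloxy)-3-methoxyphenyl]pent-3-en-2-yl]-4-bromo-2-methoxycyclohexa-2,4-dien-1-one (ring sp3 carbon undefined, not isolated) | COC1=CC(Br)=CC([C@@H](COCc2ccccc2)/C(=C/C)c2ccc(OCc3ccccc3)c(OC)c2)C1=O | intermediate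
12 | 2-[(2S,3Z)-1-(benzyloxy)-3-[4-(benzyloxy)-3-methoxyphenyl]pent-3-en-2-yl]-4-bromo-6-methoxyphenol | COc1cc(Br)cc([C@@H](COCc2ccccc2)/C(=C/C)c2ccc(OCc3ccccc3)c(OC)c2)c1O | intermediate
13 | 2-(benzyloxy)-1-[(2S,3Z)-1-(benzyloxy)-3-[4-(benzyloxy)-3-methoxyphenyl]pent-3-en-2-yl]-5-bromo-3-methoxybenzene | COc1cc(Br)cc([C@@H](COCc2ccccc2)/C(=C/C)c2ccc(OCc3ccccc3)c(OC)c2)c1OCc1ccccc1 | intermediate
14 | (R)-epichlorohydrin | ClC[C@H]1CO1 | starting material
15 | diethyl malonate | CCOC(=O)CC(=O)OCC | starting material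
16 | ethyl (1S,5R)-2-oxo-3-oxabicyclo[3.1.0]hexane-1-carboxylate | CCOC(=O)[C@]12C[C@H]1COC2=O | intermediate
17 | arylmagnesium bromide derived from 13 (not isolated) | COc1cc([Mg]Br)cc([C@@H](COCc2ccccc2)/C(=C/C)c2ccc(OCc3ccccc3)c(OC)c2)c1OCc1ccccc1 | intermediate
18 | ethyl (4R)-4-{4-(benzyloxy)-3-[(2S,3Z)-1-(benzyloxy)-3-[4-(benzyloxy)-3-methoxyphenyl]pent-3-en-2-yl]-5-methoxybenzyl}-2-oxooxolane-3-carboxylate (C3 epimers) | CCOC(=O)C1C(=O)OC[C@@H]1Cc2cc(OC)c(OCc3ccccc3)c([C@@H](COCc3ccccc3)/C(=C/C)c3ccc(OCc4ccccc4)c(OC)c3)c2 | intermediate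
19 | (4R)-4-{4-(benzyloxy)-3-[(2S,3Z)-1-(benzyloxy)-3-[4-(benzyloxy)-3-methoxyphenyl]pent-3-en-2-yl]-5-methoxybenzyl}oxolan-2-one | O=C1OC[C@@H](C1)Cc2cc(OC)c(OCc3ccccc3)c([C@@H](COCc3ccccc3)/C(=C/C)c3ccc(OCc4ccccc4)c(OC)c3)c2 | intermediate
20 | 4-(benzyloxy)-3-methoxybenzyl alcohol | COc1cc(CO)ccc1OCc1ccccc1 | starting material
21 | 4-(benzyloxy)-3-methoxybenzyl bromide | COc1cc(CBr)ccc1OCc1ccccc1 | intermediate
22 | lithium enolate of 19 (not isolated) | [Li]OC1=C[C@@H](Cc2cc(OC)c(OCc3ccccc3)c([C@@H](COCc3ccccc3)/C(=C/C)c3ccc(OCc4ccccc4)c(OC)c3)c2)CO1 | intermediate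
23 | (3R,4R)-3-[4-(benzyloxy)-3-methoxybenzyl]-4-{4-(benzyloxy)-3-[(2S,3Z)-1-(benzyloxy)-3-[4-(benzyloxy)-3-methoxyphenyl]pent-3-en-2-yl]-5-methoxybenzyl}oxolan-2-one | COc1cc(C[C@H]2C(=O)OC[C@@H]2Cc2cc(OC)c(OCc3ccccc3)c([C@@H](COCc3ccccc3)/C(=C/C)c3ccc(OCc4ccccc4)c(OC)c3)c2)ccc1OCc1ccccc1 | intermediate
24 | diol from 23 (two new carbinol centres undefined, not isolated) | COc1cc(C[C@H]2C(=O)OC[C@@H]2Cc2cc(OC)c(OCc3ccccc3)c([C@@H](COCc3ccccc3)C(O)(C(C)O)c3ccc(OCc4ccccc4)c(OC)c3)c2)ccc1OCc1ccccc1 | intermediate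
25 | (3R,4R)-3-[4-(benzyloxy)-3-methoxybenzyl]-4-{4-(benzyloxy)-3-[(2S)-3-(benzyloxy)-1-[4-(benzyloxy)-3-methoxyphenyl]-1-oxopropan-2-yl]-5-methoxybenzyl}oxolan-2-one | COc1cc(C[C@H]2C(=O)OC[C@@H]2Cc2cc(OC)c(OCc3ccccc3)c([C@@H](COCc3ccccc3)C(=O)c3ccc(OCc4ccccc4)c(OC)c3)c2)ccc1OCc1ccccc1 | intermediate
26 | (3R,4R)-3-(4-hydroxy-3-methoxybenzyl)-4-{4-hydroxy-3-[(2S)-3-hydroxy-1-(4-hydroxy-3-methoxyphenyl)-1-oxopropan-2-yl]-5-methoxybenzyl}oxolan-2-one | COc1cc(C[C@H]2C(=O)OC[C@@H]2Cc2cc(OC)c(O)c([C@@H](CO)C(=O)c3ccc(O)c(OC)c3)c2)ccc1O | target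

**Step count and risks**

Total step count: 14. Longest linear sequence: 12 steps (steps 1–7, 9, 10, 12, 13, 14).

The three steps most likely to fail:

1. Step 6 (Claisen rearrangement). The risk is erosion of chirality transfer, either through the methyl-inside rotamer or through Lewis-acid ionisation and recombination of the allyl aryl ether, together with cyclisation of the product phenol onto the styrene. The fallback replaces the intramolecular sigmatropic transfer by an intermolecular copper-mediated anti-SN2′ arylation with 1,3-chirality transfer; it sets out from 8 and 9 and comes back to the route at 13. Alcohol 8 would be esterified (picolinic acid, EDC, DMAP) to (2S,3E)-5-(benzyloxy)-3-[4-(benzyloxy)-3-methoxyphenyl]pent-3-en-2-yl pyridine-2-carboxylate F1. Phenol 9 would be iodinated ortho to the OH (NIS, cat. TsOH) to 4-bromo-2-iodo-6-methoxyphenol F2 and benzylated (BnBr, K2CO3) to 2-(benzyloxy)-5-bromo-1-iodo-3-methoxybenzene F3. Selective iodine–magnesium exchange (i-PrMgCl·LiCl, THF, −40 °C) would give [2-(benzyloxy)-5-bromo-3-methoxyphenyl]magnesium chloride F4. With CuBr·SMe2 this should displace the picolinate of F1 in the anti-SN2′ sense, delivering the aryl group to the alkene face opposite the chelating leaving group and so giving 13 directly with the same (2S,3Z) configuration.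

2. Step 5 (Mitsunobu etherification). The risk is SN2′ attack of the phenoxide, elimination to a diene, or partial loss of configuration at the hindered allylic carbinol. The fallback forms the aryl–oxygen bond instead of the alkyl–oxygen bond, with retention at carbon, and therefore uses the enantiomeric alcohol; it sets out from 4 and comes back at 10. Transfer hydrogenation of 4 with the (R,R)-catalyst would give (R)-5-(benzyloxy)pent-3-yn-2-ol F5. Hydrostannation as in step 3 would give (2R,3Z)-5-(benzyloxy)-3-(tributylstannyl)pent-3-en-2-ol F6, and Stille coupling with 7 as in step 4 would give (2R,3E)-5-(benzyloxy)-3-[4-(benzyloxy)-3-methoxyphenyl]pent-3-en-2-ol F7. Copper-catalysed Ullmann-type O-arylation of F7 with commercial 4-bromo-1-iodo-2-methoxybenzene (CuI, 3,4,7,8-tetramethyl-1,10-phenanthroline, Cs2CO3, toluene, 80 °C) should react only at the C–I bond and give 10 with the carbinol configuration retained.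

3. Step 14 (global hydrogenolysis). The risk is slow cleavage of the primary benzyl ether, which on prolonged exposure allows over-reduction of the aryl ketone or epimerisation of the α-aryl centre. The fallback is a non-reductive Lewis-acid debenzylation with a cation scavenger (BCl3, pentamethylbenzene, CH2Cl2, −78 °C); it sets out from 25 and comes back at 26, and forms no new compound, entered below as none F0.

**Further compounds**

F1 | step 6 | (2S,3E)-5-(benzyloxy)-3-[4-(benzyloxy)-3-methoxyphenyl]pent-3-en-2-yl pyridine-2-carboxylate | C[C@H](OC(=O)c1ccccn1)/C(c1ccc(OCc2ccccc2)c(OC)c1)=C/COCc1ccccc1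
F2 | step 6 | 4-bromo-2-iodo-6-methoxyphenol | COc1cc(Br)cc(I)c1O
F3 | step 6 | 2-(benzyloxy)-5-bromo-1-iodo-3-methoxybenzene | COc1cc(Br)cc(I)c1OCc1ccccc1
F4 | step 6 | [2-(benzyloxy)-5-bromo-3-methoxyphenyl]magnesium chloride | COc1cc(Br)cc([Mg]Cl)c1OCc1ccccc1
F5 | step 5 | (R)-5-(benzyloxy)pent-3-yn-2-ol | C[C@@H](O)C#CCOCc1ccccc1
F6 | step 5 | (2R,3Z)-5-(benzyloxy)-3-(tributylstannyl)pent-3-en-2-ol | C[C@@H](O)/C([Sn](CCCC)(CCCC)CCCC)=C/COCc1ccccc1
F7 | step 5 | (2R,3E)-5-(benzyloxy)-3-[4-(benzyloxy)-3-methoxyphenyl]pent-3-en-2-ol | C[C@@H](O)/C(c1ccc(OCc2ccccc2)c(OC)c1)=C/COCc1ccccc1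
F0 | step 14 | none | none
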